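Numbering follows the tetralone: C1 is the carbonyl carbon, C4 the aryl-bearing carbon, ring A the catechol ring, ring B the cyclohexanone ring.

**Plan**
- Retrosynthesis: with the three benzyl ethers in place and C1 stepped back from ketone to ether, ring B is cut at C4–C4a and C1–C8a.
- Both bonds leave ring A from adjacent carbons directly beside the C8 oxygen. Ring A is therefore a 3-alkoxyaryne and C1–C4 a four-carbon diene with oxygen on C1 and the naphthyl group on C4, which is what allows an aryne Diels–Alder reaction.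
- Forward: a naphthylmethyl phosphonate (from 1,5-dimethoxynaphthalene) and an auxiliary-bearing 3-alkoxyacrolein are joined by Horner–Wadsworth–Emmons olefination to the (1E,3E)-diene. The silylaryl triflate comes from 2,3-dihydroxybenzaldehyde.
- The aryne cycloaddition closes ring B, the only ring made. C2=C3 is then saturated, the auxiliary hydrolysed off, C1 oxidised and the benzyl ethers removed.
- Stereochemistry: C4 (S) is set in the cycloaddition by the (1S,2R)-2-phenylcyclohexyl group on the C1 oxygen. C1 is set cis to C4 in the same step and is erased on oxidation.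

Key step: step 15

Assumption: the dienyl ether is taken to react through its s-trans O–C1 conformer with the carbinol C–H in the enol ether plane, which puts the phenyl ring over the face leading to (4R); on this model the (1S,2R)-alcohol gives (4S), and the mirror-image alcohol would be used if the sense proved opposite.

**Route**

Step 1
Reactants: 1 1,5-dimethoxynaphthalene
Product: 3 4,8-dimethoxy-1-naphthaldehyde, via iminium chloride 2 (not isolated)
Conditions: POCl3, DMF, toluene, 100 °C; then H2O
Reagents that add atoms: N,N-dimethylformamide CN(C)C=O (formyl carbon); water O (carbonyl oxygen)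
Why: Vilsmeier–Haack formylation attacks the position para to one methoxy group and peri to the other, the only activated type of site in this symmetric arene, so a single aldehyde should result after hydrolysis of the iminium salt.

Step 2
Reactants: 3 4,8-dimethoxy-1-naphthaldehyde
Product: 4 4-hydroxy-8-methoxy-1-naphthaldehyde
Conditions: EtSNa, DMF, 110 °C; then aq. HCl
Reagents that add atoms: none
Why: Thiolate demethylation (SN2 at the methyl group) should be selective for the 4-methoxy group, because only its naphtholate is conjugated with the para formyl group, while the peri 8-methoxy group is not in conjugation with it.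

Step 3
Reactants: 4 4-hydroxy-8-methoxy-1-naphthaldehyde
Product: 5 4-(benzyloxy)-8-methoxy-1-naphthaldehyde
Conditions: BnBr, K2CO3, DMF, rt
Reagents that add atoms: benzyl bromide BrCc1ccccc1
Why: Williamson etherification of the acidic, formyl-conjugated naphthol is straightforward and gives a protecting group that falls together with the catechol benzyl ethers at the end.

Step 4
Reactants: 5 4-(benzyloxy)-8-methoxy-1-naphthaldehyde
Product: 6 [4-(benzyloxy)-8-methoxynaphthalen-1-yl]methanol
Conditions: NaBH4, MeOH/THF, 0 °C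
Reagents that add atoms: none
Why: Borohydride reduction of an aryl aldehyde to the primary benzylic alcohol leaves both ethers untouched.

Step 5
Reactants: 6 [4-(benzyloxy)-8-methoxynaphthalen-1-yl]methanol
Product: 7 diethyl {[4-(benzyloxy)-8-methoxynaphthalen-1-yl]methyl}phosphonate
Conditions: P(OEt)3, ZnI2, toluene, reflux
Reagents that add atoms: triethyl phosphite CCOP(OCC)OCC
Why: The ZnI2-promoted Michaelis–Arbuzov reaction converts electron-rich benzylic alcohols directly into phosphonates through the benzylic iodide, avoiding isolation of a labile naphthylmethyl halide.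

Step 6
Reactants: 8 (1S,2R)-2-phenylcyclohexan-1-ol; 9 ethyl propiolate
Product: 10 ethyl (2E)-3-{[(1S,2R)-2-phenylcyclohexyl]oxy}prop-2-enoate
Conditions: PBu3 (cat.), CH2Cl2, rt
Reagents that add atoms: none
Why: Phosphine-catalysed oxa-Michael addition of a secondary alcohol to a propiolate gives the trans β-alkoxyacrylate and does not touch the two auxiliary stereocentres.

Step 7
Reactants: 10 ethyl (2E)-3-{[(1S,2R)-2-phenylcyclohexyl]oxy}prop-2-enoate
Product: 11 (2E)-3-{[(1S,2R)-2-phenylcyclohexyl]oxy}prop-2-en-1-ol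
Conditions: DIBAL-H, CH2Cl2, −78 °C; then aq. potassium sodium tartrate
Reagents that add atoms: none
Why: DIBAL-H reduces the unsaturated ester in 1,2-fashion to the allylic alcohol with retention of the enol ether geometry, and the basic work-up protects the acid-labile product.

Step 8
Reactants: 11 (2E)-3-{[(1S,2R)-2-phenylcyclohexyl]oxy}prop-2-en-1-ol
Product: 12 (2E)-3-{[(1S,2R)-2-phenylcyclohexyl]oxy}prop-2-enal
Conditions: MnO2, CH2Cl2, rt
Reagents that add atoms: none
Why: Allylic oxidation with MnO2 is neutral and selective and should give the vinylogous formate without isomerising or hydrolysing the enol ether.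

Step 9
Reactants: 7 diethyl {[4-(benzyloxy)-8-methoxynaphthalen-1-yl]methyl}phosphonate; 12 (2E)-3-{[(1S,2R)-2-phenylcyclohexyl]oxy}prop-2-enal
Product: 13 1-(benzyloxy)-5-methoxy-4-[(1E,3E)-4-{[(1S,2R)-2-phenylcyclohexyl]oxy}buta-1,3-dien-1-yl]naphthalene
Conditions: 7, NaHMDS, THF, −78 °C; then 12, −78 °C to rt
Reagents that add atoms: none
Why: Horner–Wadsworth–Emmons olefination with a benzylic phosphonate anion adds 1,2 to the enal and gives the E aryl-alkene, while the E enol ether is carried through unchanged, so the (1E,3E)-diene is expected.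

Step 10
Reactants: 14 2,3-dihydroxybenzaldehyde
Product: 15 2,3-bis(benzyloxy)benzaldehyde
Conditions: BnBr, K2CO3, DMF, 60 °C
Reagents that add atoms: benzyl bromide BrCc1ccccc1
Why: Double Williamson etherification of the catechol is routine, and the formyl group is kept as the handle for introducing the third oxygen.

Step 11
Reactants: 15 2,3-bis(benzyloxy)benzaldehyde
Product: 17 2,3-bis(benzyloxy)phenol, via aryl formate 16 (not isolated)
Conditions: mCPBA, CH2Cl2, rt; then K2CO3 (cat.), MeOH, rt
Reagents that add atoms: mCPBA OOC(=O)c1cccc(Cl)c1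
Why: In this Dakin-type Baeyer–Villiger oxidation the electron-rich aryl group migrates to give the aryl formate, which mild methanolysis converts into the phenol.

Step 12
Reactants: 17 2,3-bis(benzyloxy)phenol
Product: 18 2,3-bis(benzyloxy)phenyl N-isopropylcarbamate
Conditions: i-PrNCO, Et3N (cat.), CH2Cl2, rt
Reagents that add atoms: isopropyl isocyanate CC(C)N=C=O
Why: Base-catalysed addition of the phenol to the isocyanate installs a directing group that can later be removed under mild, non-nucleophilic conditions.

Step 13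
Reactants: 18 2,3-bis(benzyloxy)phenyl N-isopropylcarbamate
Product: 22 2,3-bis(benzyloxy)-6-(trimethylsilyl)phenyl N-isopropylcarbamate, via N-silyl carbamate 19 (not isolated), via aryllithium 20 (not isolated), via N-silyl C-silyl carbamate 21 (not isolated)
Conditions: TBSOTf, TMEDA, Et2O, 0 °C to rt; n-BuLi, TMEDA, −78 °C; TMSCl, −78 °C to rt; aq. NaHSO4
Reagents that add atoms: chlorotrimethylsilane C[Si](C)(C)Cl
Why: Directed ortho-metalation: after in situ N-silylation the carbamate directs n-BuLi/TMEDA to C6, the only free ortho position, the aryllithium is trapped by TMSCl, and the N–Si bond is hydrolysed on work-up.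

Step 14
Reactants: 22 2,3-bis(benzyloxy)-6-(trimethylsilyl)phenyl N-isopropylcarbamate
Product: 24 2,3-bis(benzyloxy)-6-(trimethylsilyl)phenyl trifluoromethanesulfonate, via silylphenol 23 (not isolated)
Conditions: DBU, Et2NH, MeCN, 40 °C; then PhNTf2, rt
Reagents that add atoms: N-phenylbis(trifluoromethanesulfonimide) O=S(=O)(N(c1ccccc1)S(=O)(=O)C(F)(F)F)C(F)(F)F
Why: DBU triggers E1cB loss of isopropyl isocyanate (scavenged by diethylamine) and the phenoxide is triflated in the same flask, so the protodesilylation-prone silylphenol is never handled.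

Step 15
Reactants: 24 2,3-bis(benzyloxy)-6-(trimethylsilyl)phenyl trifluoromethanesulfonate; 13 1-(benzyloxy)-5-methoxy-4-[(1E,3E)-4-{[(1S,2R)-2-phenylcyclohexyl]oxy}buta-1,3-dien-1-yl]naphthalene
Product: 26 (1S,4S)-7,8-bis(benzyloxy)-4-[4-(benzyloxy)-8-methoxynaphthalen-1-yl]-1-{[(1S,2R)-2-phenylcyclohexyl]oxy}-1,4-dihydronaphthalene, via 3,4-bis(benzyloxy)benzyne 25 (not isolated)
Conditions: 24 (1.5 equiv), CsF, MeCN/THF, rt
Reagents that add atoms: none
Why: Proposed new method: fluoride removes the trimethylsilyl group of 24 and expels triflate to give aryne 25, which the s-cis (1E,3E)-diene 13 takes up in a concerted suprafacial [4+2] cycloaddition; the closest known reaction type is the aryne Diels–Alder reaction of acyclic 1,4-disubstituted dienes to cis-1,4-dihydronaphthalenes, including versions with carbon-bound auxiliaries, whereas facial control by an oxygen-bound auxiliary is untested. Ring B closes as a six-membered carbocycle by this intermolecular two-bond annulation, with C4–C4a and C1–C8a formed on the same diene face. Because both outward groups of the E,E-diene are carried to one side, C1 and C4 emerge cis, and their absolute configuration (4S, 1S) is set by the (1S,2R)-2-phenylcyclohexyl group, whose phenyl ring lies over the C1 terminus on one face so that the aryne bonds to the other. The step needs regioselectivity, which the C8 benzyloxy group secures by distorting the aryne so that the carbon meta to it (future C4a) is electrophilic, while the enol ether oxygen makes C4 the nucleophilic diene terminus and the bulky naphthyl end avoids the benzyloxy flank. It also needs [4+2] to win over [2+2] and ene pathways, which the easily reached s-cis conformer of an E,E-diene favours, and it needs facial selectivity, for which the auxiliary is the only control element.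

Step 16
Reactants: 26 (1S,4S)-7,8-bis(benzyloxy)-4-[4-(benzyloxy)-8-methoxynaphthalen-1-yl]-1-{[(1S,2R)-2-phenylcyclohexyl]oxy}-1,4-dihydronaphthalene
Product: 27 (1S,4S)-7,8-bis(benzyloxy)-4-[4-(benzyloxy)-8-methoxynaphthalen-1-yl]-1-{[(1S,2R)-2-phenylcyclohexyl]oxy}-1,2,3,4-tetrahydronaphthalene
Conditions: 2-nitrobenzenesulfonylhydrazide, Et3N, CH2Cl2, rt (26 used promptly)
Reagents that add atoms: none
Why: Diimide transfers two hydrogens to the cis-disubstituted C2=C3 bond from the face opposite the two cis substituents, without double-bond migration, without touching benzyl ethers or benzylic C–O bonds, and without affecting C1 or C4; it also removes the risk of aromatisation by loss of the alkoxy group.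

Step 17
Reactants: 27 (1S,4S)-7,8-bis(benzyloxy)-4-[4-(benzyloxy)-8-methoxynaphthalen-1-yl]-1-{[(1S,2R)-2-phenylcyclohexyl]oxy}-1,2,3,4-tetrahydronaphthalene
Product: 28 (4S)-7,8-bis(benzyloxy)-4-[4-(benzyloxy)-8-methoxynaphthalen-1-yl]-1,2,3,4-tetrahydronaphthalen-1-ol (mixture of C1 epimers)
Conditions: 1 M aq. HCl/1,4-dioxane (1:2), 50 °C
Reagents that add atoms: water O
Why: Acid-catalysed SN1 hydrolysis ionises the benzylic C1–O bond (the cation is stabilised by the ortho benzyloxy group), and in a water-rich medium capture by water should outrun proton loss; the auxiliary alcohol 8 is released for recovery, C4 is not involved, and the C1 epimer mixture is irrelevant.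

Step 18
Reactants: 28 (4S)-7,8-bis(benzyloxy)-4-[4-(benzyloxy)-8-methoxynaphthalen-1-yl]-1,2,3,4-tetrahydronaphthalen-1-ol
Product: 29 (4S)-7,8-bis(benzyloxy)-4-[4-(benzyloxy)-8-methoxynaphthalen-1-yl]-3,4-dihydronaphthalen-1(2H)-one
Conditions: Dess–Martin periodinane, CH2Cl2, 0 °C to rt
Reagents that add atoms: none
Why: Dess–Martin oxidation converts both C1 epimers into the one ketone under near-neutral conditions that tolerate the electron-rich arenes and leave the C4 stereocentre alone.

Step 19
Reactants: 29 (4S)-7,8-bis(benzyloxy)-4-[4-(benzyloxy)-8-methoxynaphthalen-1-yl]-3,4-dihydronaphthalen-1(2H)-one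
Product: 30 (4S)-7,8-dihydroxy-4-(4-hydroxy-8-methoxynaphthalen-1-yl)-3,4-dihydronaphthalen-1(2H)-one
Conditions: H2 (1 atm), 10% Pd/C, EtOAc/MeOH, rt
Reagents that add atoms: none
Why: Hydrogenolysis over Pd/C cleaves the three aryl benzyl ethers quickly at 1 atm, while the methyl ether, the aryl ketone and the C4 stereocentre should survive if the reaction is stopped at full debenzylation.

**Compound list**
1 | 1,5-dimethoxynaphthalene | COc1cccc2c(OC)cccc12 | starting material
2 | [(4,8-dimethoxynaphthalen-1-yl)methylidene]dimethylammonium chloride | C[N+](C)=Cc1ccc(OC)c2cccc(OC)c12.[Cl-] | intermediate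
3 | 4,8-dimethoxy-1-naphthaldehyde | O=Cc1ccc(OC)c2cccc(OC)c12 | intermediate
4 | 4-hydroxy-8-methoxy-1-naphthaldehyde | O=Cc1ccc(O)c2cccc(OC)c12 | intermediate
5 | 4-(benzyloxy)-8-methoxy-1-naphthaldehyde | O=Cc1ccc(OCc2ccccc2)c2cccc(OC)c12 | intermediate
6 | [4-(benzyloxy)-8-methoxynaphthalen-1-yl]methanol | OCc1ccc(OCc2ccccc2)c2cccc(OC)c12 | intermediate
7 | diethyl {[4-(benzyloxy)-8-methoxynaphthalen-1-yl]methyl}phosphonate | CCOP(=O)(OCC)Cc1ccc(OCc2ccccc2)c2cccc(OC)c12 | intermediate
8 | (1S,2R)-2-phenylcyclohexan-1-ol (trans) | O[C@H]1CCCC[C@@H]1c1ccccc1 | starting material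
9 | ethyl propiolate | CCOC(=O)C#C | starting material
10 | ethyl (2E)-3-{[(1S,2R)-2-phenylcyclohexyl]oxy}prop-2-enoate | CCOC(=O)/C=C/O[C@H]1CCCC[C@@H]1c1ccccc1 | intermediate
11 | (2E)-3-{[(1S,2R)-2-phenylcyclohexyl]oxy}prop-2-en-1-ol | OC/C=C/O[C@H]1CCCC[C@@H]1c1ccccc1 | intermediate
12 | (2E)-3-{[(1S,2R)-2-phenylcyclohexyl]oxy}prop-2-enal | O=C/C=C/O[C@H]1CCCC[C@@H]1c1ccccc1 | intermediate
13 | 1-(benzyloxy)-5-methoxy-4-[(1E,3E)-4-{[(1S,2R)-2-phenylcyclohexyl]oxy}buta-1,3-dien-1-yl]naphthalene | COc1cccc2c(OCc3ccccc3)ccc(/C=C/C=C/O[C@H]3CCCC[C@@H]3c3ccccc3)c12 | intermediate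
14 | 2,3-dihydroxybenzaldehyde | O=Cc1cccc(O)c1O | starting material
15 | 2,3-bis(benzyloxy)benzaldehyde | O=Cc1cccc(OCc2ccccc2)c1OCc1ccccc1 | intermediate
16 | 2,3-bis(benzyloxy)phenyl formate | O=COc1cccc(OCc2ccccc2)c1OCc1ccccc1 | intermediate
17 | 2,3-bis(benzyloxy)phenol | Oc1cccc(OCc2ccccc2)c1OCc1ccccc1 | intermediate
18 | 2,3-bis(benzyloxy)phenyl N-isopropylcarbamate | CC(C)NC(=O)Oc1cccc(OCc2ccccc2)c1OCc1ccccc1 | intermediate
19 | 2,3-bis(benzyloxy)phenyl N-(tert-butyldimethylsilyl)-N-isopropylcarbamate | CC(C)N([Si](C)(C)C(C)(C)C)C(=O)Oc1cccc(OCc2ccccc2)c1OCc1ccccc1 | intermediate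
20 | 6-lithio derivative of 19 (aryllithium ortho to the carbamate) | [Li]c1ccc(OCc2ccccc2)c(OCc2ccccc2)c1OC(=O)N(C(C)C)[Si](C)(C)C(C)(C)C | intermediate
21 | 2,3-bis(benzyloxy)-6-(trimethylsilyl)phenyl N-(tert-butyldimethylsilyl)-N-isopropylcarbamate | C[Si](C)(C)c1ccc(OCc2ccccc2)c(OCc2ccccc2)c1OC(=O)N(C(C)C)[Si](C)(C)C(C)(C)C | intermediate
22 | 2,3-bis(benzyloxy)-6-(trimethylsilyl)phenyl N-isopropylcarbamate | C[Si](C)(C)c1ccc(OCc2ccccc2)c(OCc2ccccc2)c1OC(=O)NC(C)C | intermediate
23 | 2,3-bis(benzyloxy)-6-(trimethylsilyl)phenol (present as its DBU-H phenoxide) | C[Si](C)(C)c1ccc(OCc2ccccc2)c(OCc2ccccc2)c1O | intermediate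
24 | 2,3-bis(benzyloxy)-6-(trimethylsilyl)phenyl trifluoromethanesulfonate | C[Si](C)(C)c1ccc(OCc2ccccc2)c(OCc2ccccc2)c1OS(=O)(=O)C(F)(F)F | intermediate
25 | 3,4-bis(benzyloxy)benzyne (3,4-bis(benzyloxy)-1,2-didehydrobenzene) | C1#CC(OCc2ccccc2)=C(OCc2ccccc2)C=C1 | intermediate
26 | (1S,4S)-7,8-bis(benzyloxy)-4-[4-(benzyloxy)-8-methoxynaphthalen-1-yl]-1-{[(1S,2R)-2-phenylcyclohexyl]oxy}-1,4-dihydronaphthalene (1,4-cis) | COc1cccc2c(OCc3ccccc3)ccc([C@@H]3C=C[C@H](O[C@H]4CCCC[C@@H]4c4ccccc4)c4c3ccc(OCc5ccccc5)c4OCc5ccccc5)c12 | intermediate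
27 | (1S,4S)-7,8-bis(benzyloxy)-4-[4-(benzyloxy)-8-methoxynaphthalen-1-yl]-1-{[(1S,2R)-2-phenylcyclohexyl]oxy}-1,2,3,4-tetrahydronaphthalene | COc1cccc2c(OCc3ccccc3)ccc([C@@H]3CC[C@H](O[C@H]4CCCC[C@@H]4c4ccccc4)c4c3ccc(OCc5ccccc5)c4OCc5ccccc5)c12 | intermediate
28 | (4S)-7,8-bis(benzyloxy)-4-[4-(benzyloxy)-8-methoxynaphthalen-1-yl]-1,2,3,4-tetrahydronaphthalen-1-ol (C1 epimers) | COc1cccc2c(OCc3ccccc3)ccc([C@@H]3CCC(O)c4c3ccc(OCc5ccccc5)c4OCc5ccccc5)c12 | intermediate
29 | (4S)-7,8-bis(benzyloxy)-4-[4-(benzyloxy)-8-methoxynaphthalen-1-yl]-3,4-dihydronaphthalen-1(2H)-one | COc1cccc2c(OCc3ccccc3)ccc([C@@H]3CCC(=O)c4c3ccc(OCc5ccccc5)c4OCc5ccccc5)c12 | intermediate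
30 | (4S)-7,8-dihydroxy-4-(4-hydroxy-8-methoxynaphthalen-1-yl)-3,4-dihydronaphthalen-1(2H)-one | COc1cccc2c(O)ccc([C@@H]3CCC(=O)c4c3ccc(O)c4O)c12 | target

**Step count**
- Total: 19 steps.
- Longest linear sequence: 11 steps (steps 1–5, 9, 15–19, from 1,5-dimethoxynaphthalene).

**Steps most likely to fail**

1. Step 15. The auxiliary may shield the diene face poorly, or in the opposite sense, so that material of the wrong C4 configuration is carried forward; the two facial adducts are diastereomers, so chromatography at 26 or 27 is the first remedy. The fallback uses known chemistry and moves stereocontrol to a reagent-controlled reduction. It sets out from ketone 29 of low enantiomeric purity, obtained by running steps 16–18 on the adduct mixture. Corey–Bakshi–Shibata reduction ((S)-2-methyl-CBS-oxazaborolidine, BH3·SMe2, THF, −20 °C) should give the (1R)-carbinol from both ketone enantiomers. From 29 this is the trans alcohol (1R,4S)-7,8-bis(benzyloxy)-4-[4-(benzyloxy)-8-methoxynaphthalen-1-yl]-1,2,3,4-tetrahydronaphthalen-1-ol F1, and from the enantiomer of 29 it is the cis alcohol (1R,4R)-7,8-bis(benzyloxy)-4-[4-(benzyloxy)-8-methoxynaphthalen-1-yl]-1,2,3,4-tetrahydronaphthalen-1-ol F2. These are diastereomers and should separate on silica. Dess–Martin oxidation of F1 comes back to the route at 29 as a single enantiomer; this reduce–separate–reoxidise sequence is an established way to resolve 4-aryl-1-tetralones.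

2. Step 17. Proton loss from the C1 benzylic cation may outrun capture by water, so that elimination to the styrene replaces hydrolysis. The fallback accepts the elimination and reinstalls the oxygen by a radical hydration. It sets out from 27: TsOH (cat.) in toluene at 80 °C should give (1R)-5,6-bis(benzyloxy)-1-[4-(benzyloxy)-8-methoxynaphthalen-1-yl]-1,2-dihydronaphthalene F3 with the C4 stereocentre of the tetralone numbering intact. Mukaiyama hydration (Co(acac)2 cat., PhSiH3, O2, THF, rt) then places oxygen on the benzylic carbon and comes back to the route at 28 (any ketone formed is already 29).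

3. Step 13. Deprotonation of a benzylic OCH2 group (followed by Wittig rearrangement) or anionic Fries migration may compete with ortho-lithiation. The fallback replaces directed metalation by halogen–lithium exchange with a retro-Brook shift, and sets out from phenol 17. Amine-mediated ortho-bromination (NBS, i-Pr2NH cat., CH2Cl2, 0 °C) should give 2,3-bis(benzyloxy)-6-bromophenol F4, since only one ortho position is free. Silylation (HMDS, THF, reflux) gives [2,3-bis(benzyloxy)-6-bromophenoxy]trimethylsilane F5. n-BuLi in THF at −78 °C effects bromine–lithium exchange and O-to-C silyl migration to the lithium phenoxide of 23, and Tf2O added to the same flask comes back to the route at 24.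

Further compounds
F1 | step 15 | (1R,4S)-7,8-bis(benzyloxy)-4-[4-(benzyloxy)-8-methoxynaphthalen-1-yl]-1,2,3,4-tetrahydronaphthalen-1-ol | COc1cccc2c(OCc3ccccc3)ccc([C@@H]3CC[C@@H](O)c4c3ccc(OCc5ccccc5)c4OCc5ccccc5)c12
F2 | step 15 | (1R,4R)-7,8-bis(benzyloxy)-4-[4-(benzyloxy)-8-methoxynaphthalen-1-yl]-1,2,3,4-tetrahydronaphthalen-1-ol | COc1cccc2c(OCc3ccccc3)ccc([C@H]3CC[C@@H](O)c4c3ccc(OCc5ccccc5)c4OCc5ccccc5)c12
F3 | step 17 | (1R)-5,6-bis(benzyloxy)-1-[4-(benzyloxy)-8-methoxynaphthalen-1-yl]-1,2-dihydronaphthalene | COc1cccc2c(OCc3ccccc3)ccc([C@@H]3CC=Cc4c3ccc(OCc5ccccc5)c4OCc5ccccc5)c12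
F4 | step 13 | 2,3-bis(benzyloxy)-6-bromophenol | Oc1c(Br)ccc(OCc2ccccc2)c1OCc1ccccc1
F5 | step 13 | [2,3-bis(benzyloxy)-6-bromophenoxy]trimethylsilane | C[Si](C)(C)Oc1c(Br)ccc(OCc2ccccc2)c1OCc1ccccc1
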